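## Retrosynthetic overview

- The target is reached from its O-benzyl ether by neutral hydrogenolysis in the last step.
- The O-benzyl ether is disconnected at C4–C5, with the C5 acetate installed in the same event: terminal enol acetate of O-benzylzingerone plus decanal, by a proposed catalytic asymmetric acyl-transfer aldol that sets C5 as S.
- The enol acetate comes from O-benzylzingerone (kinetic enolate, O-acetylation), and that from zingerone and benzyl bromide.
- No ring is formed in the route; the only ring, the guaiacol arene, is carried in from zingerone.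

Assumption: the (S,S) enantiomer of the ProPhenol ligand is taken to direct Re-face attack on decanal, as recalled (not checked) for its direct aldol reactions of methyl ketones; if the sense is the opposite, the (R,R) ligand is used with no other change.

The target is (5S)-1-(4-hydroxy-3-methoxyphenyl)-3-oxotetradecan-5-yl acetate; the SMILES descriptor corresponds to S at C5 (priorities OAc > CH2C(=O) > nonyl > H).

## Route

Step 1
Reactants: 1 zingerone, 4-(4-hydroxy-3-methoxyphenyl)butan-2-one
Product: 2 4-[4-(benzyloxy)-3-methoxyphenyl]butan-2-one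
Conditions: BnBr (1.1 equiv), K2CO3 (1.5 equiv), acetone, reflux, 12 h
Reagents that add atoms: benzyl bromide, BrCc1ccccc1
Why: Williamson ether synthesis, in which carbonate deprotonates only the phenol and the phenoxide displaces bromide by SN2 while the ketone is not enolised; no stereocenter is involved.

Step 2
Reactants: 2 4-[4-(benzyloxy)-3-methoxyphenyl]butan-2-one
Product: 4 4-[4-(benzyloxy)-3-methoxyphenyl]but-1-en-2-yl acetate, via lithium enolate 3 (not isolated)
Conditions: LiN(i-Pr)2 (1.05 equiv), THF, −78 °C, 30 min; then cannulated into Ac2O (3 equiv), THF, −78 °C to 0 °C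
Reagents that add atoms: acetic anhydride, CC(=O)OC(C)=O
Why: Kinetic enolate formation followed by O-acylation, in which the hindered amide removes a methyl proton at −78 °C and inverse addition to excess anhydride favours O- over C-acetylation, fixing the terminal enol acetate; no stereocenter is involved.

Step 3
Reactants: 4 4-[4-(benzyloxy)-3-methoxyphenyl]but-1-en-2-yl acetate, 5 decanal
Product: 6 (5S)-1-[4-(benzyloxy)-3-methoxyphenyl]-3-oxotetradecan-5-yl acetate
Conditions: (S,S)-ProPhenol (10 mol%), Et2Zn (20 mol%), MeOH (10 mol%), 4 Å MS, THF, −20 °C; 4 and 5 (1.3 equiv) added together over 6 h; then 0 °C, 12 h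
Reagents that add atoms: none
Why: Proposed new method: a chain acyl-transfer aldol in which the methoxide-primed dinuclear zinc complex strips the acetyl group from 4 to give a catalyst-bound zinc enolate, this adds inside the chiral pocket to the Re face of zinc-coordinated 5 (setting C5 as S and forming C4–C5), and the resulting zinc aldolate is acetylated by the next molecule of 4, releasing 6 and regenerating the zinc enolate, so all atoms of 4 and 5 end up in 6 and the capped product cannot undergo retro-aldol; the closest known reaction types are the dinuclear zinc ProPhenol direct aldol of methyl ketones with aldehydes, the same catalyst's acylation of alcohols by vinyl esters, and tin-alkoxide-catalysed aldol reactions of enol trichloroacetates.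

Step 4
Reactants: 6 (5S)-1-[4-(benzyloxy)-3-methoxyphenyl]-3-oxotetradecan-5-yl acetate
Product: 7 (5S)-1-(4-hydroxy-3-methoxyphenyl)-3-oxotetradecan-5-yl acetate
Conditions: H2 (1 atm), 10% Pd/C, EtOAc, rt, 2 h
Reagents that add atoms: none
Why: Catalytic hydrogenolysis of the aryl benzyl ether is neutral, so the secondary acetate, the dialkyl ketone and the elimination-prone β-acetoxy ketone unit with its C5 stereocenter are left untouched.

## Compound list

1 | zingerone, 4-(4-hydroxy-3-methoxyphenyl)butan-2-one | CC(=O)CCc1ccc(O)c(OC)c1 | starting material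
2 | 4-[4-(benzyloxy)-3-methoxyphenyl]butan-2-one | CC(=O)CCc1ccc(OCc2ccccc2)c(OC)c1 | intermediate
3 | lithium 4-[4-(benzyloxy)-3-methoxyphenyl]but-1-en-2-olate | [Li]OC(=C)CCc1ccc(OCc2ccccc2)c(OC)c1 | intermediate
4 | 4-[4-(benzyloxy)-3-methoxyphenyl]but-1-en-2-yl acetate | CC(=O)OC(=C)CCc1ccc(OCc2ccccc2)c(OC)c1 | intermediate
5 | decanal | CCCCCCCCCC=O | starting material
6 | (5S)-1-[4-(benzyloxy)-3-methoxyphenyl]-3-oxotetradecan-5-yl acetate | CCCCCCCCC[C@@H](CC(=O)CCc1ccc(OCc2ccccc2)c(OC)c1)OC(C)=O | intermediate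
7 | (5S)-1-(4-hydroxy-3-methoxyphenyl)-3-oxotetradecan-5-yl acetate | CCCCCCCCC[C@@H](CC(=O)CCc1ccc(O)c(OC)c1)OC(C)=O | target

## Step count and risks

Total step count: 4. Longest linear sequence: 4 steps (1 → 2 → 4 → 6 → 7), with 5 joining at step 3.

**Step 3 (proposed new step).** Possible failures are slow acetyl transfer to the chelated zinc aldolate, C-acetylation of the zinc enolate by 4 to a zinc-binding β-diketone, loss of acetic acid from 6 to the enone, self-aldol of 5, or low enantioselectivity.

The fallback uses known chemistry, sets out from 2 and 5, and comes back at 6. Ketone 2 is converted with LiN(i-Pr)2 in THF at −78 °C into lithium enolate 3, which adds to 5 to give lithium 1-[4-(benzyloxy)-3-methoxyphenyl]-3-oxotetradecan-5-olate F1. Quenching with aqueous NH4Cl gives rac-1-[4-(benzyloxy)-3-methoxyphenyl]-5-hydroxytetradecan-3-one F2. Dehydration with catalytic p-TsOH in toluene at 60 °C gives (E)-1-[4-(benzyloxy)-3-methoxyphenyl]tetradec-4-en-3-one F3. Copper-catalysed asymmetric conjugate borylation then gives (5S)-1-[4-(benzyloxy)-3-methoxyphenyl]-5-(4,4,5,5-tetramethyl-1,3,2-dioxaborolan-2-yl)tetradecan-3-one F4. The conditions are CuCl, NaOt-Bu, B2pin2, MeOH, THF, rt, with the enantiomer of 1-[2-(diphenylphosphino)ferrocenyl]ethyldicyclohexylphosphine that gives the 5S product. Oxidation with NaBO3·4H2O in THF/H2O proceeds with retention to (5S)-1-[4-(benzyloxy)-3-methoxyphenyl]-5-hydroxytetradecan-3-one F5. Acetylation with Ac2O, pyridine and catalytic DMAP in CH2Cl2 at 0 °C gives 6.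

**Step 2.** Possible failures are competing C-acetylation or contamination by the internal enol acetate.

The fallback sets out from 2 and comes back at 4. Lithium enolate 3, made from 2 as before, is trapped on oxygen with ClP(O)(OEt)2 to give 4-[4-(benzyloxy)-3-methoxyphenyl]but-1-en-2-yl diethyl phosphate F6. Further LiN(i-Pr)2 (2.2 equiv, −78 °C to rt) eliminates diethyl phosphate to give lithium 4-[4-(benzyloxy)-3-methoxyphenyl]but-1-yn-1-ide F7. Aqueous NH4Cl work-up gives 1-(benzyloxy)-4-(but-3-yn-1-yl)-2-methoxybenzene F8. Ruthenium-catalysed Markovnikov addition of acetic acid ([RuCl2(p-cymene)]2, P(2-furyl)3, Na2CO3, AcOH, toluene, 50 °C) gives 4. The position of the alkyne fixes the terminal enol acetate, and no enolate acylation is involved.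

**Step 4.** This is the least likely of the three to fail; possible failures are catalyst poisoning by zinc residues or partial loss of the acetate.

The fallback changes the protecting group, sets out from 1, and comes back at 7. Silylation of 1 with TIPSCl and imidazole in DMF gives 4-{3-methoxy-4-[(triisopropylsilyl)oxy]phenyl}butan-2-one F9. LiN(i-Pr)2 in THF at −78 °C gives lithium 4-{3-methoxy-4-[(triisopropylsilyl)oxy]phenyl}but-1-en-2-olate F10. Inverse quench into Ac2O gives 4-{3-methoxy-4-[(triisopropylsilyl)oxy]phenyl}but-1-en-2-yl acetate F11. The step 3 aldol with 5 gives (5S)-1-{3-methoxy-4-[(triisopropylsilyl)oxy]phenyl}-3-oxotetradecan-5-yl acetate F12. Desilylation with Bu4NF buffered by AcOH in THF at 0 °C gives 7 without hydrogen or palladium.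

## Further compounds

F1 | step 3 | lithium 1-[4-(benzyloxy)-3-methoxyphenyl]-3-oxotetradecan-5-olate (racemic) | CCCCCCCCCC(O[Li])CC(=O)CCc1ccc(OCc2ccccc2)c(OC)c1
F2 | step 3 | rac-1-[4-(benzyloxy)-3-methoxyphenyl]-5-hydroxytetradecan-3-one | CCCCCCCCCC(O)CC(=O)CCc1ccc(OCc2ccccc2)c(OC)c1
F3 | step 3 | (E)-1-[4-(benzyloxy)-3-methoxyphenyl]tetradec-4-en-3-one | CCCCCCCCC/C=C/C(=O)CCc1ccc(OCc2ccccc2)c(OC)c1
F4 | step 3 | (5S)-1-[4-(benzyloxy)-3-methoxyphenyl]-5-(4,4,5,5-tetramethyl-1,3,2-dioxaborolan-2-yl)tetradecan-3-one | CCCCCCCCC[C@@H](CC(=O)CCc1ccc(OCc2ccccc2)c(OC)c1)B1OC(C)(C)C(C)(C)O1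
F5 | step 3 | (5S)-1-[4-(benzyloxy)-3-methoxyphenyl]-5-hydroxytetradecan-3-one | CCCCCCCCC[C@@H](CC(=O)CCc1ccc(OCc2ccccc2)c(OC)c1)O
F6 | step 2 | 4-[4-(benzyloxy)-3-methoxyphenyl]but-1-en-2-yl diethyl phosphate | CCOP(=O)(OCC)OC(=C)CCc1ccc(OCc2ccccc2)c(OC)c1
F7 | step 2 | lithium 4-[4-(benzyloxy)-3-methoxyphenyl]but-1-yn-1-ide | [Li]C#CCCc1ccc(OCc2ccccc2)c(OC)c1
F8 | step 2 | 1-(benzyloxy)-4-(but-3-yn-1-yl)-2-methoxybenzene | C#CCCc1ccc(OCc2ccccc2)c(OC)c1
F9 | step 4 | 4-{3-methoxy-4-[(triisopropylsilyl)oxy]phenyl}butan-2-one | CC(=O)CCc1ccc(O[Si](C(C)C)(C(C)C)C(C)C)c(OC)c1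
F10 | step 4 | lithium 4-{3-methoxy-4-[(triisopropylsilyl)oxy]phenyl}but-1-en-2-olate | [Li]OC(=C)CCc1ccc(O[Si](C(C)C)(C(C)C)C(C)C)c(OC)c1
F11 | step 4 | 4-{3-methoxy-4-[(triisopropylsilyl)oxy]phenyl}but-1-en-2-yl acetate | CC(=O)OC(=C)CCc1ccc(O[Si](C(C)C)(C(C)C)C(C)C)c(OC)c1
F12 | step 4 | (5S)-1-{3-methoxy-4-[(triisopropylsilyl)oxy]phenyl}-3-oxotetradecan-5-yl acetate | CCCCCCCCC[C@@H](CC(=O)CCc1ccc(O[Si](C(C)C)(C(C)C)C(C)C)c(OC)c1)OC(C)=O
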